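**Retrosynthetic overview**
1. The oxirane ring is made last. After a final deacetylation, the step before it is epoxidation of a 2,4-cis-2-aryl-4-benzyl-3-methyleneoxolane on the face anti to both substituents.
2. The exocyclic alkene and the C4–H centre come from a 2-aryl-4-benzyl-2,5-dihydrofuran-3-carbaldehyde by reductive 1,3-transposition through an allylic diazene. The formyl carbon ends as the oxirane CH2.
3. The five-membered O-ring is formed first, in one three-component operation from O-acetylconiferaldehyde, propargyl alcohol and an aryl iodide. O1–C2 forms by oxa-Michael addition, C3–C4 by 5-exo-dig enamine attack on the palladium-bound alkyne, and the benzylic CH–aryl bond by reductive elimination.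
4. Enabling feature, in the oxolane ring (O1, aryl-bearing C2, spiro C3, benzyl-bearing C4, C5): C2, C3 and the oxirane CH2 are the β-, α- and formyl carbons of a cinnamaldehyde. O1–C5–C4 plus the exocyclic benzylic CH2 is the O–C–C≡C chain of propargyl alcohol. Nucleophilic O1 therefore meets electrophilic C2, and nucleophilic C3 meets electrophilic C4.

Key step: step 3

Assumption: the sense of induction is taken from the usual shielding model of diarylprolinol silyl ethers (attack on the β-carbon of the E, s-trans iminium ion anti to the CPh2(OSiMe3) group). On this model the (R)-amine gives the required (S)-configured C2 of the dihydrofuran.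

Step 1
Reactants: 1 2-methoxyphenyl acetate
Product: 2 5-iodo-2-methoxyphenyl acetate
Conditions: NIS (1.05 equiv), CF3CO2H (0.3 equiv), MeCN, rt
Reagents that add atoms: N-iodosuccinimide, O=C1CCC(=O)N1I
Why: Electrophilic aromatic iodination in which the methoxy group, the stronger donor, directs para to itself (meta to the weakly donating acetoxy group), so that C5 is iodinated.

Step 2
Reactants: 3 (E)-3-(4-hydroxy-3-methoxyphenyl)prop-2-enal (coniferaldehyde)
Product: 4 (E)-2-methoxy-4-(3-oxoprop-1-en-1-yl)phenyl acetate
Conditions: Ac2O, pyridine, DMAP (cat.), CH2Cl2, 0 °C to rt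
Reagents that add atoms: acetic anhydride, CC(=O)OC(C)=O
Why: Standard O-acetylation of a phenol, which protects it and turns the para substituent into a net acceptor so that the β-carbon of the enal stays electrophilic for step 3.

Step 3
Reactants: 4 (E)-2-methoxy-4-(3-oxoprop-1-en-1-yl)phenyl acetate; 5 prop-2-yn-1-ol (3 equiv); 2 5-iodo-2-methoxyphenyl acetate
Product: 8 (S)-2-(4-acetoxy-3-methoxyphenyl)-4-(3-acetoxy-4-methoxybenzyl)-2,5-dihydrofuran-3-carbaldehyde, via propargyl ether aldehyde 6 (not isolated), via arylidene aldehyde 7 (not isolated)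
Conditions: (R)-2-[diphenyl(trimethylsilyloxy)methyl]pyrrolidine (20 mol %), Pd(PPh3)4 (5 mol %), AcOH (20 mol %), NaOAc (1.5 equiv), THF–DMSO 4:1, Ar, rt to 40 °C
Reagents that add atoms: none
Why: Proposed new method: the amine and 4 form an iminium ion, 5 adds reversibly through oxygen to its β-carbon (O1–C2 bond, adduct 6 held as its enamine), the enamine carbon then attacks, anti to the metal, the tethered alkyne that is π-bound to the arylpalladium iodide formed from 2 and zerovalent palladium (C3–C4 bond), reductive elimination joins the vinyl carbon to the aryl group to give 7, and a proton shift through the dienamine moves the alkene into conjugation to give 8. The closest known reaction types are the amine/palladium co-catalysed domino oxa-Michael/carbocyclisation of propargyl alcohol with enals, which ends in protonation of the vinylpalladium species, and the palladium-catalysed three-component coupling of propargyl alkoxides, arylidene malonates and aryl iodides, in which a malonate enolate plays the part of the enamine; the proposal merges the two. The oxolane ring closes in the 5-exo-dig mode. The one stereocentre that is kept, C2, is controlled by the CPh2(OSiMe3) group of the (R)-amine, which shields one face of the iminium ion and lets only the (R)-configured adduct 6 cyclise quickly while its epimer reverts (dynamic kinetic asymmetric transformation); the C3 centre of 7 is erased on isomerisation. The step needs exo instead of endo closure and ring closure instead of alkynylation or Heck insertion of 2: the unsubstituted alkyne terminus and the three-atom C2–O1–C5 tether secure the first, the intramolecular nucleophile, the β-aryl substitution of 4 and the absence of copper salts and strong base the second. The para-acetoxy group makes the aryl ring of 4 a net acceptor, which keeps C2 electrophilic enough for the oxa-Michael step.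

Step 4
Reactants: 8 (S)-2-(4-acetoxy-3-methoxyphenyl)-4-(3-acetoxy-4-methoxybenzyl)-2,5-dihydrofuran-3-carbaldehyde
Product: 9 (S,E)-tosylhydrazone of 8
Conditions: TsNHNH2 (1.05 equiv), THF, rt
Reagents that add atoms: p-toluenesulfonyl hydrazide, Cc1ccc(cc1)S(=O)(=O)NN
Why: Condensation of an aldehyde with a sulfonyl hydrazide to the E-hydrazone under neutral conditions, which leaves the aryl acetates and the C2 stereocentre untouched.

Step 5
Reactants: 9 (S,E)-tosylhydrazone of 8
Product: 11 (2R,4R)-2-(4-acetoxy-3-methoxyphenyl)-4-(3-acetoxy-4-methoxybenzyl)-3-methyleneoxolane (2,4-cis), via allylic diazene 10 (not isolated)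
Conditions: catecholborane (2.5 equiv), CHCl3, −10 to 0 °C; then NaOAc·3H2O (3 equiv), reflux
Reagents that add atoms: none
Why: Hutchins–Kabalka reductive transposition, in which catecholborane reduces the C=N bond, acetate triggers loss of sulfinate to diazene 10, and the concerted retro-ene loss of N2 moves the alkene to the exocyclic position while passing hydrogen to C4 on the ring face anti to the C2 aryl group, which sets the 2,4-cis relation.

Step 6
Reactants: 11 (2R,4R)-2-(4-acetoxy-3-methoxyphenyl)-4-(3-acetoxy-4-methoxybenzyl)-3-methyleneoxolane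
Product: 12 (3S,4S,7S)-4-(4-acetoxy-3-methoxyphenyl)-7-(3-acetoxy-4-methoxybenzyl)-1,5-dioxaspiro[2.4]heptane
Conditions: dimethyldioxirane (1.2 equiv, solution in acetone), CH2Cl2, −20 to 0 °C
Reagents that add atoms: dimethyldioxirane, CC1(C)OO1
Why: Epoxidation of a 1,1-disubstituted alkene with a neutral dioxirane, in which the C2 aryl and C4 benzyl groups lie on the same face of the oxolane, so oxygen should enter from the open opposite face and set the spiro centre with the oxirane oxygen trans to both groups.

Step 7
Reactants: 12 (3S,4S,7S)-4-(4-acetoxy-3-methoxyphenyl)-7-(3-acetoxy-4-methoxybenzyl)-1,5-dioxaspiro[2.4]heptane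
Product: 13 (3S,4S,7S)-4-(4-hydroxy-3-methoxyphenyl)-7-(3-hydroxy-4-methoxybenzyl)-1,5-dioxaspiro[2.4]heptane (target)
Conditions: K2CO3 (0.2 equiv), MeOH, 0 °C; aq. NH4Cl
Reagents that add atoms: none
Why: Base-catalysed transesterification (Zemplén-type methanolysis) cleaves aryl acetates quickly at 0 °C, conditions under which the hindered spiro-oxirane and the benzylic ether should persist.

**Compound list**
1 | 2-methoxyphenyl acetate | COc1ccccc1OC(C)=O | starting material
2 | 5-iodo-2-methoxyphenyl acetate | COc1ccc(I)cc1OC(C)=O | intermediate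
3 | (E)-3-(4-hydroxy-3-methoxyphenyl)prop-2-enal (coniferaldehyde) | COc1cc(/C=C/C=O)ccc1O | starting material
4 | (E)-2-methoxy-4-(3-oxoprop-1-en-1-yl)phenyl acetate | COc1cc(/C=C/C=O)ccc1OC(C)=O | intermediate
5 | prop-2-yn-1-ol | C#CCO | starting material
6 | (R)-3-(4-acetoxy-3-methoxyphenyl)-3-(prop-2-yn-1-yloxy)propanal (reacts as its enamine, not isolated) | C#CCO[C@@H](c1ccc(OC(C)=O)c(OC)c1)CC=O | intermediate
7 | (2R,3R,4Z)-2-(4-acetoxy-3-methoxyphenyl)-4-(3-acetoxy-4-methoxybenzylidene)oxolane-3-carbaldehyde (not isolated) | O=C[C@H]1[C@H](c2ccc(OC(C)=O)c(OC)c2)OC/C1=C\c3ccc(OC)c(OC(C)=O)c3 | intermediate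
8 | (S)-2-(4-acetoxy-3-methoxyphenyl)-4-(3-acetoxy-4-methoxybenzyl)-2,5-dihydrofuran-3-carbaldehyde | O=CC1=C(Cc2ccc(OC)c(OC(C)=O)c2)CO[C@H]1c3ccc(OC(C)=O)c(OC)c3 | intermediate
9 | (S,E)-N'-{[2-(4-acetoxy-3-methoxyphenyl)-4-(3-acetoxy-4-methoxybenzyl)-2,5-dihydrofuran-3-yl]methylidene}-4-methylbenzenesulfonohydrazide | Cc1ccc(cc1)S(=O)(=O)N/N=C/C2=C(Cc3ccc(OC)c(OC(C)=O)c3)CO[C@H]2c4ccc(OC(C)=O)c(OC)c4 | intermediate
10 | (S)-[2-(4-acetoxy-3-methoxyphenyl)-4-(3-acetoxy-4-methoxybenzyl)-2,5-dihydrofuran-3-yl]methyldiazene (not isolated) | N=NCC1=C(Cc2ccc(OC)c(OC(C)=O)c2)CO[C@H]1c3ccc(OC(C)=O)c(OC)c3 | intermediate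
11 | (2R,4R)-2-(4-acetoxy-3-methoxyphenyl)-4-(3-acetoxy-4-methoxybenzyl)-3-methyleneoxolane (2,4-cis) | COc1ccc(C[C@H]2CO[C@@H](c3ccc(OC(C)=O)c(OC)c3)C2=C)cc1OC(C)=O | intermediate
12 | (3S,4S,7S)-4-(4-acetoxy-3-methoxyphenyl)-7-(3-acetoxy-4-methoxybenzyl)-1,5-dioxaspiro[2.4]heptane | COc1ccc(C[C@H]2CO[C@@H](c3ccc(OC(C)=O)c(OC)c3)[C@@]23CO3)cc1OC(C)=O | intermediate
13 | (3S,4S,7S)-4-(4-hydroxy-3-methoxyphenyl)-7-(3-hydroxy-4-methoxybenzyl)-1,5-dioxaspiro[2.4]heptane | COc1ccc(C[C@H]2CO[C@@H](c3ccc(O)c(OC)c3)[C@@]23CO3)cc1O | target

Total step count: 7. Longest linear sequence: 6 (steps 1, 3, 4, 5, 6, 7).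

**Steps most likely to fail**

Step 3.
- Risk: The arylpalladium iodide may be drained by alkynylation or insertion of free 5. The enamine, present only in low concentration, may be too weak a nucleophile for the neutral arylpalladium–alkyne complex, so that the oxa-Michael adduct simply reverts. Closure may also end in protonation instead of arylation.
- Fallback: This uses known chemistry, sets out from 2 and 4, and comes back to the route at 8. The alkyne carbon is replaced by a ketone at the same position. The ring then closes by the known amine-catalysed domino oxa-Michael/aldol reaction of α-hydroxy ketones with enals, and the cascade needs no metal.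
- Stille allylation of 2 (allyltributylstannane, Pd(PPh3)4, DMF, 80 °C) should give 5-allyl-2-methoxyphenyl acetate F1.
- Upjohn dihydroxylation (OsO4 cat., NMO, acetone–H2O) should give the racemic 5-(2,3-dihydroxypropyl)-2-methoxyphenyl acetate F2.
- Chemoselective oxidation of its secondary hydroxyl ([(neocuproine)Pd(OAc)]2(OTf)2 cat., benzoquinone, MeCN–H2O) should give 5-(3-hydroxy-2-oxopropyl)-2-methoxyphenyl acetate F3.
- F3 and 4 with the same (R)-amine and PhCO2H in toluene should give the 4-hydroxyoxolane-3-carbaldehyde F4. Its C2 is set by the catalyst, and the other two centres are of no consequence.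
- MsCl/Et3N should dehydrate F4 by E1cB elimination to 8.

Step 5.
- Risk: The CH2–N=NH arm rotates freely, so hydrogen transfer to C4 may show poor facial selectivity. Competing hydroboration of the product alkene is also possible.
- Fallback: This sets out from 8 and comes back at 11. Hydride is delivered from palladium instead of from a diazene.
- Luche reduction (NaBH4, CeCl3·7H2O, MeOH–THF, −40 °C) should give the allylic alcohol F5.
- ClCO2Me/pyridine should give the allylic methyl carbonate F6.
- Formate hydrogenolysis (Pd2(dba)3, PBu3, HCO2H–Et3N, THF, rt) should form the π-allyl complex on the ring face anti to the C2 aryl group. It should then pass hydride from the metal to the more substituted terminus C4, which gives the exocyclic alkene 11.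

Step 6.
- Risk: Facial selectivity may be lost, or the spiro-oxirane may rearrange or open during reaction and isolation.
- Fallback: This sets out from 11 and comes back at 13. The C–O bond at the spiro carbon is made by dihydroxylation, and the oxirane is closed only in the last operation.
- OsO4 (cat.)/NMO should attack the open face and give the 3-(hydroxymethyl)oxolan-3-ol F7.
- TsCl/pyridine at 0 °C should sulfonylate only the primary hydroxyl to give the monotosylate F8.
- K2CO3 (3 equiv) in MeOH should close the oxirane through the tertiary alkoxide (3-exo-tet) and cleave both acetates in the same flask, giving 13.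

**Further compounds**
F1 | step 3 | 5-allyl-2-methoxyphenyl acetate | C=CCc1ccc(OC)c(OC(C)=O)c1
F2 | step 3 | 5-(2,3-dihydroxypropyl)-2-methoxyphenyl acetate (racemic) | OCC(O)Cc1ccc(OC)c(OC(C)=O)c1
F3 | step 3 | 5-(3-hydroxy-2-oxopropyl)-2-methoxyphenyl acetate | OCC(=O)Cc1ccc(OC)c(OC(C)=O)c1
F4 | step 3 | (2R,3S)-2-(4-acetoxy-3-methoxyphenyl)-4-(3-acetoxy-4-methoxybenzyl)-4-hydroxyoxolane-3-carbaldehyde (C4 epimers) | O=C[C@H]1[C@H](c2ccc(OC(C)=O)c(OC)c2)OCC1(O)Cc3ccc(OC)c(OC(C)=O)c3
F5 | step 5 | (S)-[2-(4-acetoxy-3-methoxyphenyl)-4-(3-acetoxy-4-methoxybenzyl)-2,5-dihydrofuran-3-yl]methanol | OCC1=C(Cc2ccc(OC)c(OC(C)=O)c2)CO[C@H]1c3ccc(OC(C)=O)c(OC)c3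
F6 | step 5 | (S)-[2-(4-acetoxy-3-methoxyphenyl)-4-(3-acetoxy-4-methoxybenzyl)-2,5-dihydrofuran-3-yl]methyl methyl carbonate | COC(=O)OCC1=C(Cc2ccc(OC)c(OC(C)=O)c2)CO[C@H]1c3ccc(OC(C)=O)c(OC)c3
F7 | step 6 | (2S,3S,4S)-2-(4-acetoxy-3-methoxyphenyl)-4-(3-acetoxy-4-methoxybenzyl)-3-(hydroxymethyl)oxolan-3-ol | COc1ccc(C[C@H]2CO[C@@H](c3ccc(OC(C)=O)c(OC)c3)[C@@]2(O)CO)cc1OC(C)=O
F8 | step 6 | [(2S,3S,4S)-2-(4-acetoxy-3-methoxyphenyl)-4-(3-acetoxy-4-methoxybenzyl)-3-hydroxyoxolan-3-yl]methyl 4-methylbenzenesulfonate | COc1ccc(C[C@H]2CO[C@@H](c3ccc(OC(C)=O)c(OC)c3)[C@@]2(O)COS(=O)(=O)c4ccc(C)cc4)cc1OC(C)=O
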